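**Retrosynthetic overview**
- The tetralin ring is closed last: acid ionizes the benzylic C–O bond of a 2-aryl-tetrahydrofuran (lariciresinol 9'-p-coumarate) and the tethered guaiacyl ring closes by Friedel–Crafts alkylation. Until then the ring ether masks the C3-CH2OH, so only the C2-CH2OH is free for esterification.
- Lariciresinol comes from C2-symmetric (+)-pinoresinol dibenzyl ether by hydrogenolysis of the benzyl ethers and one of the two equivalent benzylic C–O bonds.
- Both tetrahydrofuran rings of the furofuran form in one flask from an epoxy cinnamyl ether: (C5H5)2TiCl epoxide opening, 5-exo radical cyclization, then iodine-triggered C–O closure.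
- The epoxy ether comes from a Sharpless kinetic-resolution epoxy alcohol and a cinnamyl bromide, both made from the vinyl Grignard adduct of O-benzylvanillin.
- Ring order: two tetrahydrofurans together, one of them reopened, then the tetralin ring from the remaining one.

Assumption: the SMILES is read as the (1S,2R,3R) isomer, i.e. (+)-isolariciresinol acylated at the CH2OH on C2; lignan locants are used below (C7/C8/C9 for the ring-A half, C7'/C8'/C9' for the pendant-aryl half; C7' becomes C1, C8' becomes C2, C8 becomes C3).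

**Step 1**
Reactants: 1 4-(benzyloxy)-3-methoxybenzaldehyde; 2 vinylmagnesium bromide
Product: 3 (±)-1-[4-(benzyloxy)-3-methoxyphenyl]prop-2-en-1-ol
Conditions: CH2=CHMgBr (1.2 eq), THF, 0 °C to rt; aq NH4Cl
Reagents that add atoms: vinylmagnesium bromide (2), C=C[Mg]Br
Why: Grignard 1,2-addition to a non-enolizable aryl aldehyde gives the racemic allylic alcohol, whose stereocentre is resolved in step 2 or erased in step 3.

**Step 2**
Reactants: 3 (±)-1-[4-(benzyloxy)-3-methoxyphenyl]prop-2-en-1-ol; 4 tert-butyl hydroperoxide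
Product: 5 (R)-[4-(benzyloxy)-3-methoxyphenyl][(2S)-oxiran-2-yl]methanol
Conditions: Ti(OiPr)4 (0.2 eq), D-(−)-DIPT (0.3 eq), TBHP (0.55 eq), 4 Å MS, CH2Cl2, −20 °C, stopped near 50% conversion
Reagents that add atoms: tert-butyl hydroperoxide (4), CC(C)(C)OO
Why: Sharpless asymmetric epoxidation run as a kinetic resolution: with D-(−)-DIPT the (S)-alcohol is epoxidized much faster and gives the erythro epoxy alcohol, fixing the benzylic centre C7' as R (the 2S epoxide centre is sacrificial), while unreacted (R)-3 is recovered.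

**Step 3**
Reactants: 3 (±)-1-[4-(benzyloxy)-3-methoxyphenyl]prop-2-en-1-ol (a second portion, or the (R)-enriched alcohol recovered in step 2); 6 phosphorus tribromide
Product: 7 1-(benzyloxy)-4-[(1E)-3-bromoprop-1-en-1-yl]-2-methoxybenzene
Conditions: PBr3 (0.4 eq), Et2O, 0 °C; used crude at once
Reagents that add atoms: phosphorus tribromide (6), BrP(Br)Br
Why: Bromination with allylic transposition (SN2'/ion pair) gives the conjugated E-cinnamyl bromide and erases the stereocentre, so either enantiomer of 3 serves.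

**Step 4**
Reactants: 5 (R)-[4-(benzyloxy)-3-methoxyphenyl][(2S)-oxiran-2-yl]methanol; 7 1-(benzyloxy)-4-[(1E)-3-bromoprop-1-en-1-yl]-2-methoxybenzene
Product: 8 (2S)-2-[(R)-[4-(benzyloxy)-3-methoxyphenyl]{[(2E)-3-[4-(benzyloxy)-3-methoxyphenyl]prop-2-en-1-yl]oxy}methyl]oxirane
Conditions: NaH (1.1 eq), THF/DMF 4:1, 0 °C; then 7 (1.2 eq), Bu4NI (0.1 eq), 0 °C to rt
Reagents that add atoms: cinnamyl bromide (7), COc1cc(/C=C/CBr)ccc1OCc1ccccc1
Why: Williamson ether synthesis in an aprotic medium, where O-alkylation by the reactive allylic bromide outruns Payne rearrangement of the epoxy alkoxide; no stereocentre is touched.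

**Step 5**
Reactants: 8 (2S)-2-[(R)-[4-(benzyloxy)-3-methoxyphenyl]{[(2E)-3-[4-(benzyloxy)-3-methoxyphenyl]prop-2-en-1-yl]oxy}methyl]oxirane
Product: 11 (+)-pinoresinol dibenzyl ether, via bis-titanium cyclization product 9 (not isolated), via benzylic iodide 10 (not isolated)
Conditions: (C5H5)2TiCl2 (2.5 eq), Zn dust, THF, rt, the green (C5H5)2TiCl solution added dropwise to 8 in THF, rt; then I2 (1.3 eq), same flask, rt to 60 °C; aq Na2S2O3
Reagents that add atoms: none
Why: Nugent–RajanBabu epoxide opening by trivalent titanium gives the C8' radical, which closes 5-exo-trig onto the styrene through a chair-like Beckwith–Houk transition state with the C7' aryl pseudo-equatorial (2,3-trans, 3,4-cis, so C7' sets C8' and C8), and after capture of the benzylic radical by a second (C5H5)2TiCl, iodine gives a benzylic iodide that the cis titanium alkoxide displaces (SN1-like, aryl exo) to close the second tetrahydrofuran, a cascade known for racemic furofuran lignans.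

**Step 6**
Reactants: 11 (+)-pinoresinol dibenzyl ether
Product: 12 (+)-lariciresinol
Conditions: H2 (1 atm), 10% Pd/C, EtOAc/EtOH 1:1, rt, followed by HPLC and stopped at maximum 12
Reagents that add atoms: none
Why: Pd-catalysed hydrogenolysis first removes both aryl benzyl ethers and then one of the two homotopic benzylic C–O bonds of the C2-symmetric furofuran, so the same monocleavage product forms whichever ring opens, with C8 and C8' untouched.

**Step 7**
Reactants: 12 (+)-lariciresinol; 13 (E)-p-coumaric acid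
Product: 14 (+)-lariciresinol 9'-O-(E)-p-coumarate
Conditions: 13 (1.1 eq), PPh3 (1.3 eq), DIAD (1.3 eq), THF, 0 °C to rt
Reagents that add atoms: (E)-p-coumaric acid (13), OC(=O)/C=C/c1ccc(O)cc1
Why: Mitsunobu esterification uses the carboxylic acid (pKa about 4.5) as nucleophile in preference to the three phenols (pKa about 10) and activates only the single aliphatic primary alcohol, so no phenol protection is needed and no stereocentre is involved.

**Step 8**
Reactants: 14 (+)-lariciresinol 9'-O-(E)-p-coumarate
Product: 15 [(1S,2R,3R)-7-hydroxy-1-(4-hydroxy-3-methoxyphenyl)-3-(hydroxymethyl)-6-methoxy-1,2,3,4-tetrahydronaphthalen-2-yl]methyl (2E)-3-(4-hydroxyphenyl)prop-2-enoate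
Conditions: TFA (10 eq), CH2Cl2, 0 °C to rt
Reagents that add atoms: none
Why: Acid ionizes the benzylic C–O bond (p-hydroxybenzyl cation), freeing the C3-CH2OH, and the tethered guaiacyl ring closes by intramolecular Friedel–Crafts alkylation para to its OMe with the aryl equatorial and trans to the C2 substituent (1S) while C2 and C3 are retained, as in the known lariciresinol to isolariciresinol rearrangement.

**Compound list**
1 | 4-(benzyloxy)-3-methoxybenzaldehyde (O-benzylvanillin) | COc1cc(C=O)ccc1OCc1ccccc1 | starting material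
2 | vinylmagnesium bromide, CH2=CHMgBr | C=C[Mg]Br | starting material
3 | (±)-1-[4-(benzyloxy)-3-methoxyphenyl]prop-2-en-1-ol | COc1cc(C(O)C=C)ccc1OCc1ccccc1 | intermediate
4 | tert-butyl hydroperoxide | CC(C)(C)OO | starting material
5 | (R)-[4-(benzyloxy)-3-methoxyphenyl][(2S)-oxiran-2-yl]methanol (erythro) | COc1cc([C@@H](O)[C@@H]2CO2)ccc1OCc1ccccc1 | intermediate
6 | phosphorus tribromide, PBr3 | BrP(Br)Br | starting material
7 | 1-(benzyloxy)-4-[(1E)-3-bromoprop-1-en-1-yl]-2-methoxybenzene | COc1cc(/C=C/CBr)ccc1OCc1ccccc1 | intermediate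
8 | (2S)-2-[(R)-[4-(benzyloxy)-3-methoxyphenyl]{[(2E)-3-[4-(benzyloxy)-3-methoxyphenyl]prop-2-en-1-yl]oxy}methyl]oxirane | COc1cc([C@@H](OC/C=C/c2ccc(OCc3ccccc3)c(OC)c2)[C@@H]2CO2)ccc1OCc1ccccc1 | intermediate
9 | bis-titanium cyclization product: the 2,3-trans-3,4-cis oxolane of 12 with both phenols as benzyl ethers, CH2O–TiCl(C5H5)2 at C3 and ArCH[TiCl(C5H5)2] at C4 (benzylic centre unassigned) | COc1cc(C([Ti](Cl)(C4C=CC=C4)C4C=CC=C4)[C@H]2CO[C@@H]([C@H]2CO[Ti](Cl)(C4C=CC=C4)C4C=CC=C4)c2ccc(OCc3ccccc3)c(OC)c2)ccc1OCc1ccccc1 | intermediate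
10 | benzylic iodide: the same oxolane with CH2O–TiCl(C5H5)2 at C3 and ArCH(I) at C4 | COc1cc(C(I)[C@H]2CO[C@@H]([C@H]2CO[Ti](Cl)(C4C=CC=C4)C4C=CC=C4)c2ccc(OCc3ccccc3)c(OC)c2)ccc1OCc1ccccc1 | intermediate
11 | (+)-pinoresinol dibenzyl ether, (1S,3aR,4S,6aR)-1,4-bis[4-(benzyloxy)-3-methoxyphenyl]tetrahydro-1H,3H-furo[3,4-c]furan | COc1cc([C@H]2OC[C@H]3[C@@H]2CO[C@@H]3c2ccc(OCc4ccccc4)c(OC)c2)ccc1OCc1ccccc1 | intermediate
12 | (+)-lariciresinol, 4-[(2S,3R,4R)-4-[(4-hydroxy-3-methoxyphenyl)methyl]-3-(hydroxymethyl)oxolan-2-yl]-2-methoxyphenol | COc1cc(C[C@H]2CO[C@@H]([C@H]2CO)c2ccc(O)c(OC)c2)ccc1O | intermediate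
13 | (E)-p-coumaric acid | OC(=O)/C=C/c1ccc(O)cc1 | starting material
14 | (+)-lariciresinol 9'-O-(E)-p-coumarate, [(2S,3R,4R)-2-(4-hydroxy-3-methoxyphenyl)-4-[(4-hydroxy-3-methoxyphenyl)methyl]oxolan-3-yl]methyl (2E)-3-(4-hydroxyphenyl)prop-2-enoate | COc1cc(C[C@H]2CO[C@@H]([C@H]2COC(=O)/C=C/c2ccc(O)cc2)c2ccc(O)c(OC)c2)ccc1O | intermediate
15 | [(1S,2R,3R)-7-hydroxy-1-(4-hydroxy-3-methoxyphenyl)-3-(hydroxymethyl)-6-methoxy-1,2,3,4-tetrahydronaphthalen-2-yl]methyl (2E)-3-(4-hydroxyphenyl)prop-2-enoate (CNP0403384.1) | COc1cc([C@H]2c3cc(O)c(OC)cc3C[C@@H](CO)[C@@H]2COC(=O)/C=C/c2ccc(O)cc2)ccc1O | target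

**Totals and risks**
Total step count: 8. Longest linear sequence: 7 (steps 1, 2, 4, 5, 6, 7, 8; step 3 is a one-step branch from 3).

Most likely to fail, first: step 5. The β-titanoxy radical can be deoxygenated to the alkene before it cyclizes, and the benzylic iodide can eliminate instead of closing the second ring. The fallback sets out from 8 and comes back at 12. The (C5H5)2TiCl cyclization is quenched with a proton source (2,4,6-collidine hydrochloride, no iodine), which stops at the reductively terminated monocycle (+)-lariciresinol dibenzyl ether F1. A short hydrogenolysis (H2, Pd/C, EtOAc, stopped after two equivalents of H2) then removes only the aryl benzyl ethers and gives 12, so 11 and step 6 are bypassed.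

Second: step 6. The first and second benzylic C–O cleavages have similar rates, so over-reduction competes and the yield of 12 is limited (recovered pinoresinol can be resubmitted). The fallback sets out from 11 and comes back at 12. Hydrogenolysis is driven to completion (H2, Pd/C, EtOH with a little AcOH), giving (−)-secoisolariciresinol F2 with no selectivity question. One p-hydroxybenzyl unit is then oxidized with DDQ (1.0 eq, dioxane, rt) to the quinone methide, which is trapped 5-exo by the CH2OH on the neighbouring carbon. Because F2 is C2-symmetric, either arene gives 12; a benzylic epimer would not matter, since that centre is erased in step 8.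

Third: step 7. Phenol O-alkylation under Mitsunobu conditions could erode the chemoselectivity. The fallback sets out from 12 and comes back at 14. All three hydroxyls are acylated with commercial (E)-4-acetoxycinnamic acid (3.5 eq, DCC, DMAP, CH2Cl2) to give (+)-lariciresinol tris[(E)-4-acetoxycinnamate] F3. Pyrrolidine (CH2Cl2, 0 °C) then cleaves the five aryl esters (two aryl cinnamates, three aryl acetates) and leaves the alkyl cinnamate, giving 14.

**Further compounds**
F1 | step 5 | (+)-lariciresinol dibenzyl ether, [(2S,3R,4R)-2-[4-(benzyloxy)-3-methoxyphenyl]-4-{[4-(benzyloxy)-3-methoxyphenyl]methyl}oxolan-3-yl]methanol | COc1cc(C[C@H]2CO[C@@H]([C@H]2CO)c2ccc(OCc3ccccc3)c(OC)c2)ccc1OCc1ccccc1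
F2 | step 6 | (−)-secoisolariciresinol, (2R,3R)-2,3-bis[(4-hydroxy-3-methoxyphenyl)methyl]butane-1,4-diol | COc1cc(C[C@@H](CO)[C@H](CO)Cc2ccc(O)c(OC)c2)ccc1O
F3 | step 7 | (+)-lariciresinol tris[(E)-4-acetoxycinnamate] (both phenols and the 9'-OH acylated) | COc1cc(C[C@H]2CO[C@@H]([C@H]2COC(=O)/C=C/c2ccc(OC(C)=O)cc2)c2ccc(OC(=O)/C=C/c3ccc(OC(C)=O)cc3)c(OC)c2)ccc1OC(=O)/C=C/c1ccc(OC(C)=O)cc1
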